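4 questions stand here, and behind them one: does heat buy target, or does the gas hold the flasks level?

- the flask that comes out highest in amount of target, in percent of the substrate charged, or "all alike" when all lie within 1.5 percentage points (west / north-west / east / all alike)
- target at the end, in percent of the substrate charged, west
- target at the end, in percent of the substrate charged, north-west
- target at the end, in percent of the substrate charged, east

the same everywhere: gas 4.5 mM (held)
- Sunday's: substrate 0.019 M; temperature 115 °C; run made earlier
- Wednesday's: substrate 0.078 M; temperature 126 °C; run made earlier
- west: substrate 0.039 M; at 110 °C until 1.0 h, from then on at 130 °C; time 80 min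
- north-west: substrate 0.039 M; temperature 110 °C; time 80 min
- east: substrate 0.039 M; temperature 130 °C; time 80 min

- Sunday's (time / min: target / %, substrate / %): 5.00: 0.3, 73.2; 12.0: 3.6, 49.1; 30.0: 18.1, 26.3; 60.0: 36.5, 18.4
- Wednesday's (time / min: target / %, substrate / %): 4.00: 1.4, 55.5; 12.0: 6.1, 28.5; 20.0: 15.8, 26.4; 25.0: 18.0, 23.8

(readings scatter by 1 percentage point)

- at the start none of the gas is in solution

I turn it round. For "all alike" the gas, charged in the smaller amount, would have to act as limiting reagent. Suppose each target takes one gas. In Wednesday's run the dissolved gas is 5.77% of the charge, yet target reads 18.0% at 25.0 min, more than that. So the held gas is refilled, and the balance is one of rates, not of a stock.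

I therefore follow the fraction not yet target and read its late decay as pseudo-first-order. Wednesday's last two readings lie 5.00 min apart and differ by 2.2 percentage points against a scatter of 1 point, so there I take the longer span from 12.0 min to 25.0 min. That gives 0.0104 min⁻¹ in Wednesday's run, and the span from 30.0 min to 60.0 min gives 0.00848 min⁻¹ in Sunday's. Wednesday's, the hotter run, reads higher, but its charge is also 4.11 times Sunday's, so the two settings are mixed, and with this scatter the gap is thin. For "all alike" this constant would have to stay nearly level from 110 °C to 130 °C.

A straight line through both readings gives my clearing constant at 110 °C, the first-order decay constant of the fraction not yet target, 0.00760 min⁻¹, and 0.0111 min⁻¹ at 130 °C. Started level, east ends with 0.754 of north-west's not-yet-target, and west, hot for 20.0 min, with 0.932. Taking Sunday's last 63.5% as a measure of north-west's, my reckoning puts east ahead by 16 points, beyond the margin; "all alike" would need that ratio above 0.976, and mine stands lower.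

The forecast says east: west 44%, north-west 38%, east 57%, with the caution “Temperature and concentration are confounded”. Its east-to-north-west ratio is 0.694, lower than my 0.754.

The flasks give west 41.8%, north-west 37.2%, east 56.1%, and east stands highest. Left until 800 min, north-west reaches 99.7%, so at 80 min that flask is slow, not stopped.

    substrate ⇌ open intermediate (K = 2.70, k = 8.10 × 10⁻⁴ s⁻¹, Ea = 101 kJ mol⁻¹, ΔH = 3.00 kJ mol⁻¹)
    partner → second intermediate (k = 0.0260 s⁻¹, Ea = 117 kJ mol⁻¹)
    open intermediate + second intermediate → target (k = 0.0330 M⁻¹ s⁻¹, Ea = 84.0 kJ mol⁻¹)
    2 second intermediate → homo product (k = 0.0120 M⁻¹ s⁻¹, Ea = 63.0 kJ mol⁻¹)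
    gas ⇌ partner, rate k5*(csat - [partner]) (kL = 0.0340 s⁻¹)
    second intermediate → side product (k = 0.0120 s⁻¹, Ea = 104 kJ mol⁻¹)
    (constants at 110 °C)

Starting from north-west's 17.0% at 40.0 min, the clearing constant gives 38.8% at the end, against 37.2%.

Carried on to 2.5 h in the same flask, it gives 63.1%; the flask gives 62.2%.

Readings and results were computed on assumed constants; the scatter is artificial.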